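**Retrosynthetic overview**
- Target 43 is (3R,3′R,6′R)-siphonaxanthin 19-dodecanoate. The last skeletal bond is C15=C15′ (Wittig) between C20 phosphonium salt 19 (cyclohex-2-enyl half) and C20 keto aldehyde 40 (cyclohex-1-enyl half, laurate already in place); desilylation follows.
- The strategy rests on the E-trisubstituted C9′=C10′ alkene with its C19′ methyl, directly beside the 2,6,6-trimethylcyclohex-2-enyl ring (C1′–C6′). It is cut to the terminal C9′≡C10′ ring enyne 9, a methyl group from Me3Al (C9′–C19′) and dienyl iodide 13 (C10′–C11′), joined in one pot.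
- Enyne 9 comes from racemic α-ionone (C3′ oxidation, trans-selective reduction, lipase resolution, methyl ketone to alkyne); iodide 13 comes from (E)-3-methylpent-2-en-4-yn-1-ol.
- Half 40: C8–C9 by Nozaki–Hiyama–Kishi coupling of ring acetaldehyde 29 (from 4-oxoisophorone) with 2-iodotrienol 34; the C9=C10 geometry comes from syn-hydrostannation of ynoate 31, made from 13 and methyl propiolate (C10–C11).
- No ring is formed: the cyclohex-2-enyl ring is carried from α-ionone and the cyclohex-1-enyl ring from 4-oxoisophorone.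

Key step: step 10

Assumption: commercial α-ionone is the racemic (E)-isomer; the target SMILES is read as (3R,3′R,6′R), all-E chain, with C19 cis to C11 across C9=C10. Carotenoid numbering is used in the comments (primes = cyclohex-2-enyl half); TBSO = tert-butyldimethylsilyloxy.

**Route**

Step 1
Reactants: 1 (E)-α-ionone, racemic
Product: 2 rac-2-methyl-2-[(E)-2-(2,6,6-trimethylcyclohex-2-en-1-yl)ethenyl]-1,3-dioxolane
Conditions: Me3SiOCH2CH2OSiMe3, Me3SiOTf (cat.), CH2Cl2, −78 → −20 °C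
Reagents that add atoms: 1,2-bis(trimethylsilyloxy)ethane C[Si](C)(C)OCCO[Si](C)(C)C
Why: Low-temperature silyl-triflate-catalysed ketalisation masks the C9′ ketone as the dioxolane without shifting the C7′=C8′ double bond.

Step 2
Reactants: 2 α-ionone ketal
Product: 3 rac-3,5,5-trimethyl-4-[(E)-2-(2-methyl-1,3-dioxolan-2-yl)ethenyl]cyclohex-2-en-1-one
Conditions: t-BuOOH, Rh2(caprolactamate)4 (cat.), K2CO3, CH2Cl2, rt
Reagents that add atoms: tert-butyl hydroperoxide CC(C)(C)OO
Why: Radical allylic oxidation through tert-butylperoxyl radicals converts the only ring allylic methylene (C3′) into the enone, the C6′–H being shielded by its three neighbouring substituents, and the basic medium keeps the ketal.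

Step 3
Reactants: 3 3-oxo ketal
Product: 4 rac-(1R*,4R*)-3,5,5-trimethyl-4-[(E)-2-(2-methyl-1,3-dioxolan-2-yl)ethenyl]cyclohex-2-en-1-ol (3′,6′-trans)
Conditions: LiBH(s-Bu)3, THF, −78 °C; aq. NaHCO3
Reagents that add atoms: none
Why: 1,2-Reduction of the β-methyl cyclohexenone by a bulky borohydride should deliver hydride to the face opposite the pseudo-axial C1′ methyl, which with the side chain pseudo-axial at C6′ gives mainly the trans alcohol; the minor cis isomer is removed by chromatography.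

Step 4
Reactants: 4 racemic trans alcohol
Product: 5 (1R,4R)-3,5,5-trimethyl-4-[(E)-2-(2-methyl-1,3-dioxolan-2-yl)ethenyl]cyclohex-2-en-1-ol
Conditions: lipase PS (Burkholderia cepacia lipase, immobilised), vinyl acetate, t-BuOMe, 30 °C, stopped just beyond half conversion; chromatography
Reagents that add atoms: none
Why: Lipase-catalysed kinetic resolution by transesterification should, by the empirical size rule for secondary alcohols (gem-dimethyl flank large, vinyl flank medium), acetylate the (3′S,6′S) enantiomer and leave the (3′R,6′R) alcohol, whose configuration is to be confirmed by Mosher ester analysis.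

Step 5
Reactants: 5 (1R,4R)-alcohol
Product: 6 tert-butyldimethyl{[(1R,4R)-3,5,5-trimethyl-4-[(E)-2-(2-methyl-1,3-dioxolan-2-yl)ethenyl]cyclohex-2-en-1-yl]oxy}silane
Conditions: t-BuMe2SiCl, imidazole, DMF, rt
Reagents that add atoms: tert-butyldimethylsilyl chloride CC(C)(C)[Si](C)(C)Cl
Why: Standard silylation protects the allylic C3′ hydroxyl before the acidic, basic and Lewis acidic steps that follow.

Step 6
Reactants: 6 silyl ether ketal
Product: 7 (E)-4-[(1R,4R)-4-(TBSO)-2,6,6-trimethylcyclohex-2-en-1-yl]but-3-en-2-one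
Conditions: pyridinium p-toluenesulfonate (cat.), acetone/H2O, rt
Reagents that add atoms: water O
Why: Mild acid hydrolysis of the allylic ketal frees the methyl ketone while the secondary silyl ether and the C6′ centre stay intact.

Step 7
Reactants: 7 silylated hydroxy-α-ionone
Product: 9 tert-butyl{[(1R,4R)-4-[(E)-but-1-en-3-yn-1-yl]-3,5,5-trimethylcyclohex-2-en-1-yl]oxy}dimethylsilane (ring enyne), via dienyl diethyl phosphate 8 (not isolated)
Conditions: lithium diisopropylamide (1.05 equiv), THF, −78 °C; ClP(O)(OEt)2, −78 °C → rt; lithium diisopropylamide (2.3 equiv), −78 °C → rt; aq. NH4Cl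
Reagents that add atoms: none
Why: Kinetic enolisation at the methyl group, O-phosphorylation and base-induced elimination of diethyl phosphate (enol phosphate to alkyne) give the terminal enyne, the low temperature keeping the hindered C6′–H untouched.

Step 8
Reactants: 10 (E)-3-methylpent-2-en-4-yn-1-ol
Product: 11 tert-butyldimethyl{[(E)-3-methylpent-2-en-4-yn-1-yl]oxy}silane
Conditions: t-BuMe2SiCl, imidazole, DMF, rt
Reagents that add atoms: tert-butyldimethylsilyl chloride CC(C)(C)[Si](C)(C)Cl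
Why: Standard silylation of the primary allylic alcohol.

Step 9
Reactants: 11 silylated pentenynol
Product: 13 (1E,3E)-5-(tert-butyldimethylsilyloxy)-1-iodo-3-methylpenta-1,3-diene, via alkenylzirconocene chloride 12 (not isolated)
Conditions: Cp2Zr(H)Cl, THF, rt; then iodine, 0 °C
Reagents that add atoms: iodine II
Why: syn-Hydrozirconation of the terminal alkyne places zirconium on the terminal carbon and iodinolysis with retention gives the (E)-alkenyl iodide, the trisubstituted alkene being inert.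

Step 10
Reactants: 9 ring enyne; 14 trimethylaluminium; 13 dienyl iodide
Product: 16 (2E,4E,6E,8E)-1-(TBSO)-3,7-dimethyl-9-[(1R,4R)-4-(TBSO)-2,6,6-trimethylcyclohex-2-en-1-yl]nona-2,4,6,8-tetraene (C20 bis-silyl ether), via alkenyldimethylalane 15 (not isolated)
Conditions: 14 (2 equiv), Cp2ZrCl2 (0.3 equiv), ClCH2CH2Cl, 0 °C → rt; then 13, ZnCl2 (cat.), Pd(PPh3)4 (cat.), THF, rt
Reagents that add atoms: trimethylaluminium (14) C[Al](C)C
Why: Cp2ZrCl2 and Me3Al form a methylzirconocene–alane pair that adds methyl and metal syn across the terminal C9′≡C10′ bond through a four-centre transition state, methyl going to the internal carbon C9′ and aluminium to C10′, which creates the C9′–C19′ bond and the E-trisubstituted alkene of alane 15. ZnCl2 then relays the alkenyl group to palladium; oxidative addition of zerovalent palladium into the C–I bond of 13, transmetalation and reductive elimination form C10′–C11′ with retention at both alkenyl carbons (Negishi coupling). The closest known reaction type is the zirconium-catalysed methylalumination of conjugated terminal enynes with in situ palladium–zinc cross-coupling, as used for retinoid and carotenoid chains. No ring is closed and no stereocentre is created. The step needs regioselectivity (methyl at C9′), syn addition and stereoretentive coupling: the first two follow from the terminal alkyne conjugated to C7′=C8′, which differentiates the two alkyne carbons electronically and sterically, and the third from the stereospecific elementary steps at palladium. The aprotic, non-basic medium leaves the doubly allylic C6′–H and both silyl ethers untouched, so the (3′R,6′R) ring passes through unchanged.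

Step 11
Reactants: 16 C20 bis-silyl ether
Product: 17 (2E,4E,6E,8E)-3,7-dimethyl-9-[(1R,4R)-4-(TBSO)-2,6,6-trimethylcyclohex-2-en-1-yl]nona-2,4,6,8-tetraen-1-ol
Conditions: HF·pyridine, excess pyridine, THF, 0 °C
Reagents that add atoms: none
Why: Buffered fluoride cleaves the unhindered primary allylic silyl ether much faster than the hindered secondary ring silyl ether, and the excess pyridine protects the acid-labile tetraenol.

Step 12
Reactants: 17 C20 tetraenol
Product: 19 {(2E,4E,6E,8E)-3,7-dimethyl-9-[(1R,4R)-4-(TBSO)-2,6,6-trimethylcyclohex-2-en-1-yl]nona-2,4,6,8-tetraen-1-yl}triphenylphosphonium bromide, via allylic bromide 18 (not isolated)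
Conditions: CBr4 (1.1 equiv), PPh3 (2.2 equiv), CH2Cl2, −20 °C → rt, dark
Reagents that add atoms: triphenylphosphine c1ccc(cc1)P(c1ccccc1)c1ccccc1; carbon tetrabromide BrC(Br)(Br)Br
Why: Appel bromination under acid-free conditions followed by in situ displacement of the reactive allylic bromide at its primary terminus by the excess phosphine gives the salt without ionising the C3′ allylic silyl ether.

Step 13
Reactants: 20 4-oxoisophorone
Product: 21 (6R)-2,2,6-trimethylcyclohexane-1,4-dione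
Conditions: baker's yeast (Saccharomyces cerevisiae), sucrose, H2O, 30 °C
Reagents that add atoms: none
Why: Ene-reductase-mediated hydrogenation of the enedione C=C by fermenting yeast sets the C6 methyl-bearing centre as R under enzyme control.

Step 14
Reactants: 21 (6R)-dione
Product: 22 (4R,6R)-4-hydroxy-2,2,6-trimethylcyclohexan-1-one
Conditions: LiBH(s-Bu)3 (1 equiv), THF, −78 °C; aq. NaHCO3
Reagents that add atoms: none
Why: The bulky hydride reduces only the unhindered C4 ketone and attacks equatorially, away from the axial C2 methyl, so the new hydroxyl is trans to the C6 methyl, which is the (4R) centre that becomes C3.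

Step 15
Reactants: 22 hydroxy ketone
Product: 23 (4R,6R)-4-(TBSO)-2,2,6-trimethylcyclohexan-1-one
Conditions: t-BuMe2SiCl, imidazole, DMF, rt
Reagents that add atoms: tert-butyldimethylsilyl chloride CC(C)(C)[Si](C)(C)Cl
Why: Standard silylation of the secondary alcohol.

Step 16
Reactants: 23 silyloxy ketone
Product: 24 (4R)-4-(TBSO)-2,6,6-trimethylcyclohex-1-en-1-yl trifluoromethanesulfonate
Conditions: KN(SiMe3)2, THF, −78 °C; PhNTf2, −78 → 0 °C
Reagents that add atoms: N-phenylbis(trifluoromethanesulfonimide) O=S(=O)(N(c1ccccc1)S(=O)(=O)C(F)(F)F)C(F)(F)F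
Why: The ketone can enolise only toward C6, so O-triflation gives the tetrasubstituted enol triflate (the future C5=C6 bond), erasing the relay centre and leaving C4 untouched.

Step 17
Reactants: 24 enol triflate; 25 tributyl(vinyl)stannane
Product: 26 tert-butyl{[(1R)-4-ethenyl-3,5,5-trimethylcyclohex-3-en-1-yl]oxy}dimethylsilane
Conditions: Pd2(dba)3 (cat.), AsPh3, N-methylpyrrolidone, 60 °C
Reagents that add atoms: tributyl(vinyl)stannane (25) C=C[Sn](CCCC)(CCCC)CCCC
Why: Stille coupling with the weakly bound arsine ligand is suited to hindered tetrasubstituted alkenyl triflates and installs C7–C8 as a vinyl group.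

Step 18
Reactants: 26 ring diene
Product: 28 2-[(4R)-4-(TBSO)-2,6,6-trimethylcyclohex-1-en-1-yl]ethan-1-ol, via B-alkyl-9-borabicyclo[3.3.1]nonane 27 (not isolated)
Conditions: 9-borabicyclo[3.3.1]nonane, THF, 0 °C → rt; NaOH, H2O2, 0 °C
Reagents that add atoms: hydrogen peroxide OO
Why: Anti-Markovnikov hydroboration by the bulky borane takes only the monosubstituted alkene (the tetrasubstituted ring alkene is inert), and oxidation places the hydroxyl on C8.

Step 19
Reactants: 28 homoallylic alcohol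
Product: 29 2-[(4R)-4-(TBSO)-2,6,6-trimethylcyclohex-1-en-1-yl]acetaldehyde
Conditions: Dess–Martin periodinane, NaHCO3, CH2Cl2, 0 °C
Reagents that add atoms: none
Why: Buffered periodinane oxidation gives the β,γ-unsaturated aldehyde without moving the tetrasubstituted C5=C6 bond into conjugation.

Step 20
Reactants: 13 dienyl iodide; 30 methyl propiolate
Product: 31 methyl (4E,6E)-8-(TBSO)-6-methylocta-4,6-dien-2-ynoate
Conditions: Pd(PPh3)2Cl2 (cat.), CuI (cat.), K2CO3, THF, rt → 40 °C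
Reagents that add atoms: methyl propiolate (30) COC(=O)C#C
Why: Sonogashira coupling forms C10–C11 with retention of the iodide geometry, the inorganic base avoiding amine addition to the propiolate.

Step 21
Reactants: 31 dienynoate
Product: 32 methyl (2E,4E,6E)-8-(TBSO)-6-methyl-2-(tributylstannyl)octa-2,4,6-trienoate
Conditions: Bu3SnH (slow addition), Pd(PPh3)4 (cat.), THF, 0 °C
Reagents that add atoms: tributyltin hydride CCCC[SnH](CCCC)CCCC
Why: Palladium-catalysed syn-hydrostannation of an alk-2-ynoate puts hydrogen on the β-carbon (C10) and tin on the α-carbon (C9), which fixes the C9=C10 geometry with the future C19 cis to C11.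

Step 22
Reactants: 32 alkenylstannane
Product: 33 methyl (2E,4E,6E)-8-(TBSO)-2-iodo-6-methylocta-2,4,6-trienoate
Conditions: iodine (1.05 equiv), CH2Cl2, 0 °C, dark
Reagents that add atoms: iodine II
Why: Iododestannylation proceeds with retention at the alkenyl carbon, and the short, cold, dark treatment avoids iodine-catalysed alkene isomerisation.

Step 23
Reactants: 33 iodo ester
Product: 34 (2E,4E,6E)-8-(TBSO)-2-iodo-6-methylocta-2,4,6-trien-1-ol
Conditions: i-Bu2AlH (2.2 equiv), CH2Cl2, −78 °C; aq. potassium sodium tartrate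
Reagents that add atoms: none
Why: 1,2-Reduction of the conjugated ester gives the C19 allylic alcohol and leaves the alkenyl iodide intact at low temperature.

Step 24
Reactants: 34 iodotrienol; 29 ring acetaldehyde
Product: 35 (3E,5E,7E)-9-(TBSO)-3-(hydroxymethyl)-7-methyl-1-[(4R)-4-(TBSO)-2,6,6-trimethylcyclohex-1-en-1-yl]nona-3,5,7-trien-2-ol (both C8 epimers)
Conditions: CrCl2 (excess), NiCl2 (cat.), DMSO/THF, rt
Reagents that add atoms: none
Why: Nozaki–Hiyama–Kishi coupling forms C8–C9 through a nickel-generated alkenylchromium species that adds only to the aldehyde, tolerates the free hydroxyl and the enolisable aldehyde and retains the alkene geometry; the new C8 carbinol centre is uncontrolled and is removed in step 26.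

Step 25
Reactants: 35 diol; 36 dodecanoyl chloride
Product: 37 (2E,4E,6E)-8-(TBSO)-2-{1-hydroxy-2-[(4R)-4-(TBSO)-2,6,6-trimethylcyclohex-1-en-1-yl]ethyl}-6-methylocta-2,4,6-trien-1-yl dodecanoate
Conditions: 36 (1.05 equiv), 2,4,6-collidine, CH2Cl2, −78 → −30 °C
Reagents that add atoms: dodecanoyl chloride (36) CCCCCCCCCCCC(=O)Cl
Why: At low temperature with a hindered base the acid chloride acylates the primary C19 hydroxyl and not the hindered secondary C8 hydroxyl, which puts the laurate of the target in place.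

Step 26
Reactants: 37 hydroxy laurate
Product: 38 (2E,4E,6E)-8-(TBSO)-6-methyl-2-{2-[(4R)-4-(TBSO)-2,6,6-trimethylcyclohex-1-en-1-yl]acetyl}octa-2,4,6-trien-1-yl dodecanoate
Conditions: Dess–Martin periodinane, NaHCO3, CH2Cl2, 0 °C → rt
Reagents that add atoms: none
Why: Buffered periodinane oxidation converts the C8 allylic alcohol into the ketone without touching the ester, the silyl ethers or the C5=C6 position.

Step 27
Reactants: 38 keto laurate
Product: 39 (2E,4E,6E)-8-hydroxy-6-methyl-2-{2-[(4R)-4-(TBSO)-2,6,6-trimethylcyclohex-1-en-1-yl]acetyl}octa-2,4,6-trien-1-yl dodecanoate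
Conditions: HF·pyridine, excess pyridine, THF, 0 °C
Reagents that add atoms: none
Why: The primary allylic silyl ether at C15 is cleaved selectively over the secondary ring silyl ether, and the buffered fluoride spares the ester.

Step 28
Reactants: 39 C15 alcohol
Product: 40 (2E,4E,6E)-6-methyl-8-oxo-2-{2-[(4R)-4-(TBSO)-2,6,6-trimethylcyclohex-1-en-1-yl]acetyl}octa-2,4,6-trien-1-yl dodecanoate (C20 keto aldehyde)
Conditions: activated MnO2, CH2Cl2, rt
Reagents that add atoms: none
Why: MnO2 oxidises the allylic alcohol to the conjugated aldehyde under neutral conditions.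

Step 29
Reactants: 19 C20 phosphonium bromide; 40 C20 keto aldehyde
Product: 42 (3R,3′R,6′R)-3,3′-bis(TBSO)-19-dodecanoyloxy-7,8-dihydro-β,ε-caroten-8-one, via phosphorus ylide 41 (not isolated)
Conditions: 1,2-epoxybutane/EtOH, 60 °C, argon, dark; then heptane, 80 °C (Z to E equilibration at C15=C15′)
Reagents that add atoms: none
Why: Bromide opens the epoxide to an alkoxide that deprotonates the salt, and the semistabilised ylide reacts in a Wittig olefination with the aldehyde and not with the hindered conjugated C8 ketone; the near-neutral medium preserves the laurate and the C7 methylene, and the central Z isomer should equilibrate thermally to all-E.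

Step 30
Reactants: 42 bis-silyl ether
Product: 43 (3R,3′R,6′R)-19-dodecanoyloxy-3,3′-dihydroxy-7,8-dihydro-β,ε-caroten-8-one
Conditions: HF·pyridine, excess pyridine, THF, 0 °C → rt, dark
Reagents that add atoms: none
Why: Buffered fluoride removes both secondary silyl ethers without cleaving the allylic laurate or ionising the allylic C3′ alcohol.

**Compound list**
1 | (E)-α-ionone, racemic | CC1=CCCC(C)(C)C1/C=C/C(C)=O | starting material
2 | rac-2-methyl-2-[(E)-2-(2,6,6-trimethylcyclohex-2-en-1-yl)ethenyl]-1,3-dioxolane | CC1=CCCC(C)(C)C1/C=C/C1(C)OCCO1 | intermediate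
3 | rac-3,5,5-trimethyl-4-[(E)-2-(2-methyl-1,3-dioxolan-2-yl)ethenyl]cyclohex-2-en-1-one | CC1=CC(=O)CC(C)(C)C1/C=C/C1(C)OCCO1 | intermediate
4 | rac-(1R*,4R*)-3,5,5-trimethyl-4-[(E)-2-(2-methyl-1,3-dioxolan-2-yl)ethenyl]cyclohex-2-en-1-ol (both enantiomers) | CC1(OCCO1)/C=C/[C@H]1C(C)=C[C@H](O)CC1(C)C.CC1(OCCO1)/C=C/[C@@H]1C(C)=C[C@@H](O)CC1(C)C | intermediate
5 | (1R,4R)-3,5,5-trimethyl-4-[(E)-2-(2-methyl-1,3-dioxolan-2-yl)ethenyl]cyclohex-2-en-1-ol | CC1(OCCO1)/C=C/[C@H]1C(C)=C[C@H](O)CC1(C)C | intermediate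
6 | tert-butyldimethyl{[(1R,4R)-3,5,5-trimethyl-4-[(E)-2-(2-methyl-1,3-dioxolan-2-yl)ethenyl]cyclohex-2-en-1-yl]oxy}silane | CC1(OCCO1)/C=C/[C@H]1C(C)=C[C@H](O[Si](C)(C)C(C)(C)C)CC1(C)C | intermediate
7 | (E)-4-[(1R,4R)-4-(TBSO)-2,6,6-trimethylcyclohex-2-en-1-yl]but-3-en-2-one | CC(=O)/C=C/[C@H]1C(C)=C[C@H](O[Si](C)(C)C(C)(C)C)CC1(C)C | intermediate
8 | diethyl (E)-4-[(1R,4R)-4-(TBSO)-2,6,6-trimethylcyclohex-2-en-1-yl]buta-1,3-dien-2-yl phosphate (not isolated) | C=C(OP(=O)(OCC)OCC)/C=C/[C@H]1C(C)=C[C@H](O[Si](C)(C)C(C)(C)C)CC1(C)C | intermediate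
9 | tert-butyl{[(1R,4R)-4-[(E)-but-1-en-3-yn-1-yl]-3,5,5-trimethylcyclohex-2-en-1-yl]oxy}dimethylsilane | C#C/C=C/[C@H]1C(C)=C[C@H](O[Si](C)(C)C(C)(C)C)CC1(C)C | intermediate
10 | (E)-3-methylpent-2-en-4-yn-1-ol | C#C/C(C)=C/CO | starting material
11 | tert-butyldimethyl{[(E)-3-methylpent-2-en-4-yn-1-yl]oxy}silane | C#C/C(C)=C/CO[Si](C)(C)C(C)(C)C | intermediate
12 | chlorobis(cyclopentadienyl)[(1E,3E)-5-(TBSO)-3-methylpenta-1,3-dien-1-yl]zirconium (not isolated) | Cl[Zr](/C=C/C(C)=C/CO[Si](C)(C)C(C)(C)C)(C1C=CC=C1)C1C=CC=C1 | intermediate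
13 | (1E,3E)-5-(tert-butyldimethylsilyloxy)-1-iodo-3-methylpenta-1,3-diene | I/C=C/C(C)=C/CO[Si](C)(C)C(C)(C)C | intermediate
14 | trimethylaluminium | C[Al](C)C | starting material
15 | dimethyl{(1E,3E)-2-methyl-4-[(1R,4R)-4-(TBSO)-2,6,6-trimethylcyclohex-2-en-1-yl]buta-1,3-dien-1-yl}alane (not isolated) | C[Al](C)/C=C(C)/C=C/[C@H]1C(C)=C[C@H](O[Si](C)(C)C(C)(C)C)CC1(C)C | intermediate
16 | (2E,4E,6E,8E)-1-(TBSO)-3,7-dimethyl-9-[(1R,4R)-4-(TBSO)-2,6,6-trimethylcyclohex-2-en-1-yl]nona-2,4,6,8-tetraene | CC(C)(C)[Si](C)(C)OC/C=C(C)/C=C/C=C(C)/C=C/[C@H]1C(C)=C[C@H](O[Si](C)(C)C(C)(C)C)CC1(C)C | intermediate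
17 | (2E,4E,6E,8E)-3,7-dimethyl-9-[(1R,4R)-4-(TBSO)-2,6,6-trimethylcyclohex-2-en-1-yl]nona-2,4,6,8-tetraen-1-ol | OC/C=C(C)/C=C/C=C(C)/C=C/[C@H]1C(C)=C[C@H](O[Si](C)(C)C(C)(C)C)CC1(C)C | intermediate
18 | (2E,4E,6E,8E)-1-bromo-3,7-dimethyl-9-[(1R,4R)-4-(TBSO)-2,6,6-trimethylcyclohex-2-en-1-yl]nona-2,4,6,8-tetraene (not isolated) | BrC/C=C(C)/C=C/C=C(C)/C=C/[C@H]1C(C)=C[C@H](O[Si](C)(C)C(C)(C)C)CC1(C)C | intermediate
19 | {(2E,4E,6E,8E)-3,7-dimethyl-9-[(1R,4R)-4-(TBSO)-2,6,6-trimethylcyclohex-2-en-1-yl]nona-2,4,6,8-tetraen-1-yl}triphenylphosphonium bromide | [Br-].c1ccccc1[P+](c1ccccc1)(c1ccccc1)C/C=C(C)/C=C/C=C(C)/C=C/[C@H]1C(C)=C[C@H](O[Si](C)(C)C(C)(C)C)CC1(C)C | intermediate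
20 | 4-oxoisophorone (2,6,6-trimethylcyclohex-2-ene-1,4-dione) | CC1=CC(=O)CC(C)(C)C1=O | starting material
21 | (6R)-2,2,6-trimethylcyclohexane-1,4-dione | O=C1[C@H](C)CC(=O)CC1(C)C | intermediate
22 | (4R,6R)-4-hydroxy-2,2,6-trimethylcyclohexan-1-one | O=C1[C@H](C)C[C@@H](O)CC1(C)C | intermediate
23 | (4R,6R)-4-(TBSO)-2,2,6-trimethylcyclohexan-1-one | O=C1[C@H](C)C[C@@H](O[Si](C)(C)C(C)(C)C)CC1(C)C | intermediate
24 | (4R)-4-(TBSO)-2,6,6-trimethylcyclohex-1-en-1-yl trifluoromethanesulfonate | FC(F)(F)S(=O)(=O)OC1=C(C)C[C@@H](O[Si](C)(C)C(C)(C)C)CC1(C)C | intermediate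
25 | tributyl(vinyl)stannane | C=C[Sn](CCCC)(CCCC)CCCC | starting material
26 | tert-butyl{[(1R)-4-ethenyl-3,5,5-trimethylcyclohex-3-en-1-yl]oxy}dimethylsilane | C=CC1=C(C)C[C@@H](O[Si](C)(C)C(C)(C)C)CC1(C)C | intermediate
27 | 9-{2-[(4R)-4-(TBSO)-2,6,6-trimethylcyclohex-1-en-1-yl]ethyl}-9-borabicyclo[3.3.1]nonane (not isolated) | C1CC2CCCC(C1)B2CCC1=C(C)C[C@@H](O[Si](C)(C)C(C)(C)C)CC1(C)C | intermediate
28 | 2-[(4R)-4-(TBSO)-2,6,6-trimethylcyclohex-1-en-1-yl]ethan-1-ol | OCCC1=C(C)C[C@@H](O[Si](C)(C)C(C)(C)C)CC1(C)C | intermediate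
29 | 2-[(4R)-4-(TBSO)-2,6,6-trimethylcyclohex-1-en-1-yl]acetaldehyde | O=CCC1=C(C)C[C@@H](O[Si](C)(C)C(C)(C)C)CC1(C)C | intermediate
30 | methyl propiolate | COC(=O)C#C | starting material
31 | methyl (4E,6E)-8-(TBSO)-6-methylocta-4,6-dien-2-ynoate | COC(=O)C#C/C=C/C(C)=C/CO[Si](C)(C)C(C)(C)C | intermediate
32 | methyl (2E,4E,6E)-8-(TBSO)-6-methyl-2-(tributylstannyl)octa-2,4,6-trienoate | COC(=O)/C([Sn](CCCC)(CCCC)CCCC)=C\C=C\C(C)=C\CO[Si](C)(C)C(C)(C)C | intermediate
33 | methyl (2E,4E,6E)-8-(TBSO)-2-iodo-6-methylocta-2,4,6-trienoate | COC(=O)/C(I)=C\C=C\C(C)=C\CO[Si](C)(C)C(C)(C)C | intermediate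
34 | (2E,4E,6E)-8-(TBSO)-2-iodo-6-methylocta-2,4,6-trien-1-ol | OC/C(I)=C\C=C\C(C)=C\CO[Si](C)(C)C(C)(C)C | intermediate
35 | (3E,5E,7E)-9-(TBSO)-3-(hydroxymethyl)-7-methyl-1-[(4R)-4-(TBSO)-2,6,6-trimethylcyclohex-1-en-1-yl]nona-3,5,7-trien-2-ol (C8 epimers) | OC/C(=C\C=C\C(C)=C\CO[Si](C)(C)C(C)(C)C)C(O)CC1=C(C)C[C@@H](O[Si](C)(C)C(C)(C)C)CC1(C)C | intermediate
36 | dodecanoyl chloride | CCCCCCCCCCCC(=O)Cl | starting material
37 | (2E,4E,6E)-8-(TBSO)-2-{1-hydroxy-2-[(4R)-4-(TBSO)-2,6,6-trimethylcyclohex-1-en-1-yl]ethyl}-6-methylocta-2,4,6-trien-1-yl dodecanoate (C8 epimers) | CCCCCCCCCCCC(=O)OC/C(=C\C=C\C(C)=C\CO[Si](C)(C)C(C)(C)C)C(O)CC1=C(C)C[C@@H](O[Si](C)(C)C(C)(C)C)CC1(C)C | intermediate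
38 | (2E,4E,6E)-8-(TBSO)-6-methyl-2-{2-[(4R)-4-(TBSO)-2,6,6-trimethylcyclohex-1-en-1-yl]acetyl}octa-2,4,6-trien-1-yl dodecanoate | CCCCCCCCCCCC(=O)OC/C(=C\C=C\C(C)=C\CO[Si](C)(C)C(C)(C)C)C(=O)CC1=C(C)C[C@@H](O[Si](C)(C)C(C)(C)C)CC1(C)C | intermediate
39 | (2E,4E,6E)-8-hydroxy-6-methyl-2-{2-[(4R)-4-(TBSO)-2,6,6-trimethylcyclohex-1-en-1-yl]acetyl}octa-2,4,6-trien-1-yl dodecanoate | CCCCCCCCCCCC(=O)OC/C(=C\C=C\C(C)=C\CO)C(=O)CC1=C(C)C[C@@H](O[Si](C)(C)C(C)(C)C)CC1(C)C | intermediate
40 | (2E,4E,6E)-6-methyl-8-oxo-2-{2-[(4R)-4-(TBSO)-2,6,6-trimethylcyclohex-1-en-1-yl]acetyl}octa-2,4,6-trien-1-yl dodecanoate | CCCCCCCCCCCC(=O)OC/C(=C\C=C\C(C)=C\C=O)C(=O)CC1=C(C)C[C@@H](O[Si](C)(C)C(C)(C)C)CC1(C)C | intermediate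
41 | {(2E,4E,6E,8E)-3,7-dimethyl-9-[(1R,4R)-4-(TBSO)-2,6,6-trimethylcyclohex-2-en-1-yl]nona-2,4,6,8-tetraen-1-ylidene}triphenylphosphorane (not isolated) | c1ccccc1P(c1ccccc1)(c1ccccc1)=C/C=C(C)/C=C/C=C(C)/C=C/[C@H]1C(C)=C[C@H](O[Si](C)(C)C(C)(C)C)CC1(C)C | intermediate
42 | (3R,3′R,6′R)-3,3′-bis(TBSO)-19-dodecanoyloxy-7,8-dihydro-β,ε-caroten-8-one | CCCCCCCCCCCC(=O)OC\C(=C/C=C/C(C)=C/C=C/C=C(C)/C=C/C=C(C)/C=C/[C@H]1C(C)=C[C@H](O[Si](C)(C)C(C)(C)C)CC1(C)C)C(=O)CC1=C(C)C[C@@H](O[Si](C)(C)C(C)(C)C)CC1(C)C | intermediate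
43 | (3R,3′R,6′R)-19-dodecanoyloxy-3,3′-dihydroxy-7,8-dihydro-β,ε-caroten-8-one (CNP0415583.1) | CCCCCCCCCCCC(=O)OC\C(=C/C=C/C(C)=C/C=C/C=C(C)/C=C/C=C(C)/C=C/[C@H]1C(C)=C[C@H](O)CC1(C)C)C(=O)CC1=C(C)C[C@@H](O)CC1(C)C | target

Total step count: 30. Longest linear sequence: 14 steps (steps 13–19, then 24–30, from 4-oxoisophorone).

**Steps most likely to fail**

1. Step 10. The carbometalation may stall or deliver methyl with incomplete regiocontrol, the alane may ionise the allylic C3′ silyl ether, or slow transmetalation may let the alkenyl iodide homocouple. The fallback builds the same chain by carbonyl olefination and sets out from ketone 7. Horner–Wadsworth–Emmons reaction with diethyl (cyanomethyl)phosphonate (NaH, THF) should give (2E,4E)-3-methyl-5-[(1R,4R)-4-(TBSO)-2,6,6-trimethylcyclohex-2-en-1-yl]penta-2,4-dienenitrile F1, the 9′Z isomer being removed by chromatography. Reduction with i-Bu2AlH at −78 °C and hydrolysis on wet silica gives the corresponding dienal F2. A second Horner–Wadsworth–Emmons reaction with triethyl 3-methyl-4-phosphonocrotonate (LiN(SiMe3)2, THF, −78 °C) gives the C20 ethyl tetraenoate F3, and reduction with i-Bu2AlH returns to the route at alcohol 17.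

2. Step 29. The hindered polyenyl salt may convert poorly, the ylide or the transient alkoxide may displace the allylic laurate by addition to the 2-(acyloxymethyl)enone, and double-bond isomers may be hard to equilibrate. The fallback replaces the Wittig union by a Julia–Kocienski olefination and sets out from alcohol 17. Mitsunobu thioetherification with 2-mercaptobenzothiazole (PPh3, diisopropyl azodicarboxylate, THF, 0 °C) gives the allylic benzothiazolyl sulfide F4. Oxidation (H2O2, (NH4)6Mo7O24 cat., EtOH, 0 °C) gives the benzothiazolyl sulfone F5. Metalation (NaN(SiMe3)2, THF, −78 °C), addition of aldehyde 40 and thermal Z to E equilibration return to the route at 42.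

3. Step 4. The lipase may discriminate the enantiomers poorly, or prefer the opposite enantiomer to the one predicted. The fallback is a classical resolution through diastereomeric esters and sets out from racemic alcohol 4. Acylation with (1S)-camphanic chloride (pyridine, 4-dimethylaminopyridine, CH2Cl2) gives the camphanate of the (1R,4R) alcohol F6 and the camphanate of the (1S,4S) alcohol F7, which are separated by crystallisation and chromatography. Methanolysis of F6 (K2CO3, MeOH, 0 °C) returns to the route at 5.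

Further compounds
F1 | step 10 | (2E,4E)-3-methyl-5-[(1R,4R)-4-(TBSO)-2,6,6-trimethylcyclohex-2-en-1-yl]penta-2,4-dienenitrile | N#C/C=C(C)/C=C/[C@H]1C(C)=C[C@H](O[Si](C)(C)C(C)(C)C)CC1(C)C
F2 | step 10 | (2E,4E)-3-methyl-5-[(1R,4R)-4-(TBSO)-2,6,6-trimethylcyclohex-2-en-1-yl]penta-2,4-dienal | O=C/C=C(C)/C=C/[C@H]1C(C)=C[C@H](O[Si](C)(C)C(C)(C)C)CC1(C)C
F3 | step 10 | ethyl (2E,4E,6E,8E)-3,7-dimethyl-9-[(1R,4R)-4-(TBSO)-2,6,6-trimethylcyclohex-2-en-1-yl]nona-2,4,6,8-tetraenoate | CCOC(=O)/C=C(C)/C=C/C=C(C)/C=C/[C@H]1C(C)=C[C@H](O[Si](C)(C)C(C)(C)C)CC1(C)C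
F4 | step 29 | 2-({(2E,4E,6E,8E)-3,7-dimethyl-9-[(1R,4R)-4-(TBSO)-2,6,6-trimethylcyclohex-2-en-1-yl]nona-2,4,6,8-tetraen-1-yl}sulfanyl)-1,3-benzothiazole | c1ccc2sc(SC/C=C(C)/C=C/C=C(C)/C=C/[C@H]3C(C)=C[C@H](O[Si](C)(C)C(C)(C)C)CC3(C)C)nc2c1
F5 | step 29 | 2-({(2E,4E,6E,8E)-3,7-dimethyl-9-[(1R,4R)-4-(TBSO)-2,6,6-trimethylcyclohex-2-en-1-yl]nona-2,4,6,8-tetraen-1-yl}sulfonyl)-1,3-benzothiazole | O=S(=O)(C/C=C(C)/C=C/C=C(C)/C=C/[C@H]1C(C)=C[C@H](O[Si](C)(C)C(C)(C)C)CC1(C)C)c1nc2ccccc2s1
F6 | step 4 | (1R,4R)-3,5,5-trimethyl-4-[(E)-2-(2-methyl-1,3-dioxolan-2-yl)ethenyl]cyclohex-2-en-1-yl (1S)-camphanate | CC1(OCCO1)/C=C/[C@H]1C(C)=C[C@H](OC(=O)[C@]23OC(=O)[C@](C)(CC2)C3(C)C)CC1(C)C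
F7 | step 4 | (1S,4S)-3,5,5-trimethyl-4-[(E)-2-(2-methyl-1,3-dioxolan-2-yl)ethenyl]cyclohex-2-en-1-yl (1S)-camphanate | CC1(OCCO1)/C=C/[C@@H]1C(C)=C[C@@H](OC(=O)[C@]23OC(=O)[C@](C)(CC2)C3(C)C)CC1(C)C
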